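**Retrosynthetic overview**
1. 18 ⇐ open-chain acetate 15: ring B is closed last at C1–C8a by a dehydrogenative p-quinone-methide/Friedel–Crafts cyclisation (sets C1 trans to C2), then the acetate is removed.
2. 15 ⇐ arylidene lactone 12 (DIBAL-H opens the lactone and frees both phenols; a lipase masks the primary OH); C3=C4 comes from aldol condensation of lactone 7 with aldehyde 8.
3. 7 ⇐ cyclobutanone 6: the stereo-defining key step is a C–O bond formation, a catalytic asymmetric Baeyer–Villiger desymmetrisation (sets C2 = R, the only source of absolute configuration).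
4. 6 ⇐ eugenol pivalate 2 + N,N-dimethylacetamide 3 (keteniminium [2+2]); 2 ⇐ eugenol 1.
5. Ring order: cyclobutanone → γ-lactone (later opened) → carbocyclic ring B; both arenes are bought.

Assumption: the ligand antipode used in step 3 is the one that gives the (R)-lactone 7 (checked by chiral HPLC and rotation on a small run).

**Step 1**
Reactants: 1 eugenol (4-allyl-2-methoxyphenol)
Product: 2 4-allyl-2-methoxyphenyl pivalate
Conditions: PivCl, Et3N, DMAP (cat.), CH2Cl2, 0 °C → rt
Reagents that add atoms: pivaloyl chloride, CC(C)(C)C(=O)Cl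
Why: O-acylation (esterification) of the phenol; the pivalate is inert to Tf2O, peracid and a lithium enolate at −78 °C and is cleaved later by DIBAL-H without an extra step.

**Step 2**
Reactants: 2 4-allyl-2-methoxyphenyl pivalate; 3 N,N-dimethylacetamide
Product: 6 2-methoxy-4-[(3-oxocyclobutyl)methyl]phenyl pivalate, via keteniminium triflate 4 (not isolated), via cyclobutaniminium triflate 5 (not isolated)
Conditions: Tf2O, 2,4,6-collidine, ClCH2CH2Cl, −15 °C → reflux; then aq. NaHCO3, rt
Reagents that add atoms: water, O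
Why: Ghosez keteniminium–alkene [2+2] cycloaddition (the terminal alkene carbon bonds to the iminium carbon, giving the 3-substituted ring) followed by iminium hydrolysis gives the achiral, prochiral cyclobutanone, so no stereocentre is formed here.

**Step 3**
Reactants: 6 2-methoxy-4-[(3-oxocyclobutyl)methyl]phenyl pivalate
Product: 7 2-methoxy-4-{[(3R)-5-oxooxolan-3-yl]methyl}phenyl pivalate [(R)-β-arylmethyl-γ-butyrolactone]
Conditions: Sc(OTf)3 (5 mol %), chiral N,N′-dioxide ligand (5 mol %), m-CPBA (1.2 equiv), EtOAc, −20 °C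
Reagents that add atoms: m-CPBA, OOC(=O)c1cccc(Cl)c1
Why: Catalytic asymmetric Baeyer–Villiger oxidation: in the Sc-bound Criegee adduct the chiral ligand selects one of the two enantiotopic ring CH2 groups for migration, so this O-insertion (the key C–O bond) desymmetrises 6 and sets C2 as R; ring strain makes the cyclobutanone far more reactive than the aryl ester or arene.

**Step 4**
Reactants: 7 (R)-lactone; 8 4-acetoxy-3,5-dimethoxybenzaldehyde
Product: 12 (3E,4R)-3-(4-acetoxy-3,5-dimethoxybenzylidene)-4-(3-methoxy-4-pivaloyloxybenzyl)oxolan-2-one, via lithium enolate 9 (not isolated), via lithium aldolate 10 (not isolated), via β-acetoxy lactone 11 (not isolated)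
Conditions: LiHMDS (1.05 equiv), THF, −78 °C; 8; then Ac2O, DMAP (cat.), −78 → 0 °C; then DBU, rt
Reagents that add atoms: none
Why: Aldol condensation (lactone enolate addition, acetylation of the aldolate, DBU E1cB elimination) gives the more stable E-arylidene lactone, and the C4 stereocentre has no acidic hydrogen under these conditions so it is untouched.

**Step 5**
Reactants: 12 (3E,4R)-arylidene lactone
Product: 14 (2E,3R)-4-hydroxy-2-(4-hydroxy-3,5-dimethoxybenzylidene)-3-(4-hydroxy-3-methoxybenzyl)butanal, via lactol 13 (not isolated)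
Conditions: DIBAL-H (6 equiv), CH2Cl2, −78 °C; MeOH, then aq. Rochelle salt
Reagents that add atoms: none
Why: DIBAL-H partial reduction of the lactone to the lactol (the aluminium hemiacetal is stable at −78 °C) with simultaneous reductive cleavage of both aryl esters; ring–chain tautomerism then gives the conjugated hydroxy-enal and no stereocentre is involved.

**Step 6**
Reactants: 14 (2E,3R)-hydroxy-enal bis-phenol
Product: 15 (2R,3E)-3-formyl-4-(4-hydroxy-3,5-dimethoxyphenyl)-2-(4-hydroxy-3-methoxybenzyl)but-3-en-1-yl acetate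
Conditions: Novozym 435 (immobilised CAL-B), vinyl acetate, MTBE–THF, 30 °C
Reagents that add atoms: vinyl acetate, C=COC(C)=O
Why: Lipase-catalysed transesterification with an enol ester acylates only the primary aliphatic OH (phenols are not substrates), which pulls the lactol/enal equilibrium to the open chain and removes the five-membered ring that would otherwise force the wrong (cis) closure and be oxidised by DDQ.

**Step 7**
Reactants: 15 open-chain primary acetate
Product: 18 (1S,2R)-7-hydroxy-1-(4-hydroxy-3-methoxyphenyl)-2-(hydroxymethyl)-6,8-dimethoxy-1,2-dihydronaphthalene-3-carbaldehyde, via p-quinone methide 16 (not isolated), via cyclised acetate 17 (not isolated)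
Conditions: DDQ (1.0 equiv), (PhO)2P(O)OH (10 mol %), CH2Cl2, −20 → 0 °C; filter; then K2CO3, MeOH, 0 °C → rt
Reagents that add atoms: none
Why: Proposed new method: DDQ removes hydride from the benzylic CH2 para to the free guaiacyl OH (the syringyl phenol is deactivated by the conjugated enal and has no benzylic C–H) to give p-quinone methide 16, which the phosphoric acid activates by H-bonding for intramolecular 1,6-Friedel–Crafts attack by the syringyl carbon para to OMe (six-membered ring) through a half-chair transition state with the quinonoid ring and CH2OAc both pseudoaxial (no peri clash with the 8-OMe, no A1,2 strain with CHO), so C1 forms trans to C2, i.e. 1S from 2R; mild methanolysis then removes the acetate; the closest known reactions are the DDQ/TFA oxidative cyclisation of dibenzylbutyrolactones to aryltetralins and the acid-catalysed 1,6-arylation of preformed p-quinone methides, neither shown for a free bis-phenol with an enal-conjugated arene nucleophile giving a 1,2-dihydronaphthalene.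

**Compound list**
1 | eugenol (4-allyl-2-methoxyphenol) | C=CCc1ccc(O)c(OC)c1 | starting material
2 | 4-allyl-2-methoxyphenyl pivalate | C=CCc1ccc(OC(=O)C(C)(C)C)c(OC)c1 | intermediate
3 | N,N-dimethylacetamide | CC(=O)N(C)C | starting material
4 | N,N-dimethylketeniminium triflate | C=C=[N+](C)C.[O-]S(=O)(=O)C(F)(F)F | intermediate
5 | N,N-dimethyl-3-(3-methoxy-4-pivaloyloxybenzyl)cyclobutan-1-iminium triflate | C[N+](C)=C1CC(Cc2ccc(OC(=O)C(C)(C)C)c(OC)c2)C1.[O-]S(=O)(=O)C(F)(F)F | intermediate
6 | 2-methoxy-4-[(3-oxocyclobutyl)methyl]phenyl pivalate | O=C1CC(Cc2ccc(OC(=O)C(C)(C)C)c(OC)c2)C1 | intermediate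
7 | 2-methoxy-4-{[(3R)-5-oxooxolan-3-yl]methyl}phenyl pivalate | O=C1C[C@@H](Cc2ccc(OC(=O)C(C)(C)C)c(OC)c2)CO1 | intermediate
8 | 4-acetoxy-3,5-dimethoxybenzaldehyde | CC(=O)Oc1c(OC)cc(C=O)cc1OC | starting material
9 | lithium enolate of 7 (C4 = R) | [Li+].[O-]C1=C[C@@H](Cc2ccc(OC(=O)C(C)(C)C)c(OC)c2)CO1 | intermediate
10 | lithium aldolate from 9 and 8 (C4 = R; both epimers at the two new centres) | [Li+].[O-]C(c1cc(OC)c(OC(C)=O)c(OC)c1)C1C(=O)OC[C@@H]1Cc1ccc(OC(=O)C(C)(C)C)c(OC)c1 | intermediate
11 | O-acetate of aldol 10 (C4 = R; both epimers at the two new centres) | CC(=O)OC(c1cc(OC)c(OC(C)=O)c(OC)c1)C1C(=O)OC[C@@H]1Cc1ccc(OC(=O)C(C)(C)C)c(OC)c1 | intermediate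
12 | (3E,4R)-3-(4-acetoxy-3,5-dimethoxybenzylidene)-4-(3-methoxy-4-pivaloyloxybenzyl)oxolan-2-one | O=C1OC[C@H](Cc2ccc(OC(=O)C(C)(C)C)c(OC)c2)/C1=C\c1cc(OC)c(OC(C)=O)c(OC)c1 | intermediate
13 | (3E,4R)-3-(4-hydroxy-3,5-dimethoxybenzylidene)-4-(4-hydroxy-3-methoxybenzyl)oxolan-2-ol (both anomers) | OC1OC[C@H](Cc2ccc(O)c(OC)c2)/C1=C\c1cc(OC)c(O)c(OC)c1 | intermediate
14 | (2E,3R)-4-hydroxy-2-(4-hydroxy-3,5-dimethoxybenzylidene)-3-(4-hydroxy-3-methoxybenzyl)butanal | O=C/C(=C/c1cc(OC)c(O)c(OC)c1)[C@@H](Cc1ccc(O)c(OC)c1)CO | intermediate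
15 | (2R,3E)-3-formyl-4-(4-hydroxy-3,5-dimethoxyphenyl)-2-(4-hydroxy-3-methoxybenzyl)but-3-en-1-yl acetate | O=C/C(=C/c1cc(OC)c(O)c(OC)c1)[C@@H](Cc1ccc(O)c(OC)c1)COC(C)=O | intermediate
16 | (2R,3E)-3-formyl-4-(4-hydroxy-3,5-dimethoxyphenyl)-2-[(3-methoxy-4-oxocyclohexa-2,5-dien-1-ylidene)methyl]but-3-en-1-yl acetate (exocyclic quinonoid C=C geometry not defined) | O=C1C(OC)=CC(=C[C@@H](COC(C)=O)/C(C=O)=C\c2cc(OC)c(O)c(OC)c2)C=C1 | intermediate
17 | [(1S,2R)-3-formyl-7-hydroxy-1-(4-hydroxy-3-methoxyphenyl)-6,8-dimethoxy-1,2-dihydronaphthalen-2-yl]methyl acetate | COc1cc([C@H]2c3c(cc(OC)c(O)c3OC)C=C(C=O)[C@@H]2COC(C)=O)ccc1O | intermediate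
18 | (1S,2R)-7-hydroxy-1-(4-hydroxy-3-methoxyphenyl)-2-(hydroxymethyl)-6,8-dimethoxy-1,2-dihydronaphthalene-3-carbaldehyde (1,2-trans) | COc1cc([C@H]2c3c(cc(OC)c(O)c3OC)C=C(C=O)[C@@H]2CO)ccc1O | target

**Step count and risks**
Total steps: 7. Longest linear sequence: 7 (eugenol 1 → 18); 3 and 8 are bought.

The three steps most likely to fail:

Step 7 (the proposed new step). The risks are tautomerisation of 16 to the styrene (which would erase C2), over-oxidation of 17 to the arylnaphthalene, and formation of the cis isomer. The fallback uses known chemistry and sets out from 15. DDQ in MeOH–CH2Cl2 traps the quinone methide as the isolable benzylic methyl ether (3E)-3-formyl-4-(4-hydroxy-3,5-dimethoxyphenyl)-2-[(4-hydroxy-3-methoxyphenyl)(methoxy)methyl]but-3-en-1-yl acetate F3 (C2 unchanged, both epimers at the OMe carbon). BF3·OEt2 in CH2Cl2 at −40 °C then effects a classical intramolecular Friedel–Crafts alkylation with loss of methanol. This rejoins the route at 17, which is deacetylated with K2CO3/MeOH to 18.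

Step 3. The enantioselectivity for a benzyl-substituted (rather than aryl-substituted) cyclobutanone may fall below about 90% ee; recrystallising 12 can raise it. The fallback sets out from 6. Uncatalysed Baeyer–Villiger oxidation (m-CPBA, NaHCO3, CH2Cl2) gives the racemic lactone, i.e. 7 together with its enantiomer 2-methoxy-4-{[(3S)-5-oxooxolan-3-yl]methyl}phenyl pivalate F1. Preparative chiral SFC separates the two, and the route is rejoined at 7.

Step 5. The risks are over-reduction to the diol and incomplete cleavage of the hindered aryl esters. The fallback sets out from 12. Exhaustive reduction with excess DIBAL-H (CH2Cl2, −78 → 0 °C) gives (2E,3R)-2-(4-hydroxy-3,5-dimethoxybenzylidene)-3-(4-hydroxy-3-methoxybenzyl)butane-1,4-diol F2. Its p-hydroxycinnamyl alcohol is then oxidised selectively with DDQ (1.0 equiv, dioxane, 0 °C; the sinapyl alcohol → sinapaldehyde oxidation), which rejoins the route at 14.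

**Further compounds**
F1 | step 3 | 2-methoxy-4-{[(3S)-5-oxooxolan-3-yl]methyl}phenyl pivalate | O=C1C[C@H](Cc2ccc(OC(=O)C(C)(C)C)c(OC)c2)CO1
F2 | step 5 | (2E,3R)-2-(4-hydroxy-3,5-dimethoxybenzylidene)-3-(4-hydroxy-3-methoxybenzyl)butane-1,4-diol | OC/C(=C/c1cc(OC)c(O)c(OC)c1)[C@@H](Cc1ccc(O)c(OC)c1)CO
F3 | step 7 | (3E)-3-formyl-4-(4-hydroxy-3,5-dimethoxyphenyl)-2-[(4-hydroxy-3-methoxyphenyl)(methoxy)methyl]but-3-en-1-yl acetate | O=C/C(=C/c1cc(OC)c(O)c(OC)c1)[C@@H](C(OC)c1ccc(O)c(OC)c1)COC(C)=O
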